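Everything rests on cutting the aryl ketone bond C4–C4a of ring C. Ring A bears oxygen at C5, C6, C7, C8 and C8a (O1), so C4a is its only C–H. It lies ortho to O1 and to the C5 oxygen and para to the C7 oxygen, so an acyl cation tethered through O1 can attack nowhere else on that ring. One cyclodehydration thus forms C4–C4a, closes the pyranone and delivers the whole flavone in tetrabenzyl form. The precursor is an (E)-3-aryloxy-2-methoxycinnamic acid: ring A hangs on O1, ring B sits on C2, the 3-methoxy group is in place and the carboxyl carbon becomes C4. Hydrogenolysis then frees the four phenols.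

Key step: step 12

Assumption: the target has no stereocentre. The four tetrasubstituted alkenes on the way (β-chloro ester, aryl vinyl ether ester, acid, mixed anhydride) are drawn as E isomers, with the carbonyl carbon cis to chlorine or aryloxy. E/Z mixtures are expected and would be carried on unseparated, because the geometry becomes mobile in the ring closure.

**Ring A fragment**

Step 1
Reactants: 1 2,6-dimethoxyphenol (syringol)
Product: 2 2-(benzyloxy)-1,3-dimethoxybenzene
Conditions: BnBr, K2CO3, acetone, reflux
Reagents that add atoms: benzyl bromide, BrCc1ccccc1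
Why: Williamson ether synthesis of a phenoxide with a reactive benzylic bromide, installing on the future O7 a group that falls in the final hydrogenolysis.

Step 2
Reactants: 2 2-(benzyloxy)-1,3-dimethoxybenzene
Product: 3 3-(benzyloxy)-1,5-dibromo-2,4-dimethoxybenzene
Conditions: NBS (2.1 equiv), MeCN, 0 °C to rt, dark
Reagents that add atoms: N-bromosuccinimide, O=C1CCC(=O)N1Br
Why: Electrophilic aromatic bromination in which the flanked central benzyloxy group is twisted out of conjugation, so each methoxy group directs ortho/para to the two mutually meta positions next to the methoxy groups, while the polar dark conditions spare the benzylic CH2 and the unactivated phenyl ring.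

Step 3
Reactants: 3 3-(benzyloxy)-1,5-dibromo-2,4-dimethoxybenzene
Product: 5 5-(benzyloxy)-4,6-dimethoxybenzene-1,3-diol, via bis(pinacol boronate) 4 (not isolated)
Conditions: B2pin2 (2.4 equiv), Pd(dppf)Cl2 (5 mol %), KOAc, 1,4-dioxane, 90 °C; filter, then 30% H2O2, aq NaOH, THF, 0 °C, under N2
Reagents that add atoms: bis(pinacolato)diboron, CC1(C)OB(OC1(C)C)B1OC(C)(C)C(C)(C)O1 (boron and pinacol atoms stay only in 4); hydrogen peroxide, OO
Why: Double Miyaura borylation followed by boronate oxidation (aryl migration from boron to oxygen) replaces each bromine by hydroxyl at the same carbon under conditions that leave aryl ethers untouched.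

Step 4
Reactants: 5 5-(benzyloxy)-4,6-dimethoxybenzene-1,3-diol
Product: 6 3,5-bis(benzyloxy)-2,4-dimethoxyphenol
Conditions: BnBr (0.9 equiv), K2CO3 (1 equiv), acetone, 40 °C, under N2; unreacted 5 recycled
Reagents that add atoms: benzyl bromide, BrCc1ccccc1
Why: Williamson monoalkylation of a diol whose two hydroxyls are related by a mirror plane, so only one monoether can form and a deficit of benzyl bromide holds back the second alkylation.

**Ring B fragment**

Step 5
Reactants: 7 3,4-bis(benzyloxy)benzaldehyde
Product: 8 4,5-bis(benzyloxy)-2-bromobenzaldehyde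
Conditions: Br2, NaOAc, AcOH, rt
Reagents that add atoms: bromine, BrBr
Why: Electrophilic aromatic bromination at the carbon para to the 3-benzyloxy group and ortho to the formyl group, the same outcome as for veratraldehyde, with NaOAc trapping HBr to protect the benzyl ethers.

Step 6
Reactants: 8 4,5-bis(benzyloxy)-2-bromobenzaldehyde
Product: 9 4,5-bis(benzyloxy)-2-methoxybenzaldehyde
Conditions: NaOMe, CuBr (10 mol %), MeOH/DMF, 100 °C
Reagents that add atoms: sodium methoxide, [Na+].[O-]C
Why: Ullmann-type copper-catalysed methoxylation of an aryl bromide, assisted by the ortho formyl group (reversibly masked as its hemiacetal alkoxide), with benzyl ethers inert to methoxide.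

Step 7
Reactants: 9 4,5-bis(benzyloxy)-2-methoxybenzaldehyde; 10 methyl methoxyacetate
Product: 12 methyl 3-[4,5-bis(benzyloxy)-2-methoxyphenyl]-3-hydroxy-2-methoxypropanoate (racemic syn/anti mixture), via lithium enolate 11 (not isolated)
Conditions: 10, LiN(iPr)2 (LDA, commercial solution), THF, −78 °C; then 9; AcOH quench
Reagents that add atoms: lithium diisopropylamide, [Li+].CC(C)[N-]C(C)C (lithium stays only in 11)
Why: Aldol addition of a preformed ester enolate to a non-enolisable aldehyde, in which the two new stereocentres form without control and do not matter because both carbons become sp2 in steps 8 and 9.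

Step 8
Reactants: 12 methyl 3-[4,5-bis(benzyloxy)-2-methoxyphenyl]-3-hydroxy-2-methoxypropanoate
Product: 13 methyl 3-[4,5-bis(benzyloxy)-2-methoxyphenyl]-2-methoxy-3-oxopropanoate (racemic, labile at C2)
Conditions: Dess–Martin periodinane, CH2Cl2, rt
Reagents that add atoms: none
Why: Dess–Martin oxidation of a secondary benzylic alcohol under base-free conditions that avoid retro-aldol cleavage, the remaining stereocentre being erased in step 9.

Step 9
Reactants: 13 methyl 3-[4,5-bis(benzyloxy)-2-methoxyphenyl]-2-methoxy-3-oxopropanoate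
Product: 14 methyl (E)-3-[4,5-bis(benzyloxy)-2-methoxyphenyl]-3-chloro-2-methoxyprop-2-enoate
Conditions: (COCl)2, DMF, ClCH2CH2Cl, 0 to 60 °C
Reagents that add atoms: oxalyl chloride, O=C(Cl)C(=O)Cl
Why: Vilsmeier-type deoxychlorination of a β-keto ester, in which the enol oxygen, made nucleophilic by the ortho and para alkoxy groups of ring B, is activated by the chloroiminium salt and chloride then displaces DMF at the β-carbon by addition–elimination.

**Union, ring closure, deprotection**

Step 10
Reactants: 14 methyl (E)-3-[4,5-bis(benzyloxy)-2-methoxyphenyl]-3-chloro-2-methoxyprop-2-enoate; 6 3,5-bis(benzyloxy)-2,4-dimethoxyphenol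
Product: 15 methyl (E)-3-[3,5-bis(benzyloxy)-2,4-dimethoxyphenoxy]-3-[4,5-bis(benzyloxy)-2-methoxyphenyl]-2-methoxyprop-2-enoate
Conditions: Cs2CO3, DMF, 80 °C, under argon
Reagents that add atoms: none
Why: Nucleophilic vinylic substitution (addition–elimination), in which the caesium phenoxide adds to the β-carbon of the chloroacrylate and the ester enolate expels chloride, as in the classical preparation of β-aryloxy unsaturated esters from β-chloro esters.

Step 11
Reactants: 15 methyl (E)-3-[3,5-bis(benzyloxy)-2,4-dimethoxyphenoxy]-3-[4,5-bis(benzyloxy)-2-methoxyphenyl]-2-methoxyprop-2-enoate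
Product: 16 (E)-3-[3,5-bis(benzyloxy)-2,4-dimethoxyphenoxy]-3-[4,5-bis(benzyloxy)-2-methoxyphenyl]-2-methoxyprop-2-enoic acid
Conditions: LiOH, 1,4-dioxane/H2O, 50 °C; then 1 M HCl, 0 °C
Reagents that add atoms: lithium hydroxide, [Li+].[OH-]
Why: Saponification (BAc2) of a methyl ester, run without alcohol cosolvent so that no alkoxide can displace the aryloxy group, after which the carboxylate shuts off any further attack at the β-carbon.

Step 12
Reactants: 16 (E)-3-[3,5-bis(benzyloxy)-2,4-dimethoxyphenoxy]-3-[4,5-bis(benzyloxy)-2-methoxyphenyl]-2-methoxyprop-2-enoic acid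
Product: 18 5,7-bis(benzyloxy)-2-[4,5-bis(benzyloxy)-2-methoxyphenyl]-3,6,8-trimethoxy-4H-chromen-4-one, via mixed trifluoroacetic anhydride 17 (not isolated)
Conditions: (CF3CO)2O (2 equiv, slow addition), CH2Cl2 (dilute), 0 °C to rt
Reagents that add atoms: trifluoroacetic anhydride, O=C(OC(=O)C(F)(F)F)C(F)(F)F (its atoms stay only in 17)
Why: Trifluoroacetic anhydride turns acid 16 into mixed anhydride 17, whose acyl carbon gains acylium character because the β-aryloxy and α-methoxy oxygens help push out trifluoroacetate (oxonio-ketene resonance form), and C4a of ring A attacks it in an SEAr step that ends with loss of the C4a proton. The closest known reaction type is the intramolecular Friedel–Crafts acylation of 3-aryloxycinnamic and 3-aryloxyacrylic acids to flavones and chromones (Ruhemann-type cyclodehydration), run here under the mild carboxylic acid/trifluoroacetic anhydride protocol used for activated arenes. Ring C closes as a six-membered ring, 6-exo-trig at the anhydride carbonyl (6-exo-dig if the free acylium ion is the electrophile), with O1, C2 and C3 already in the tether. No stereocentre is formed, and the alkene geometry is not critical because the same resonance form lowers the C2–C3 bond order and lets the Z isomer rotate into the reactive E form. The step needs site selectivity against closure onto C6' of ring B (five-membered indenone), against lactonisation through the 2'-methoxy oxygen and against intermolecular trifluoroacetylation: C4a is the only free carbon of ring A and has two ortho oxygens and one para oxygen, C6' has a single ortho donor, methyl loss from an oxonium ion is slow with trifluoroacetate as the nucleophile, and dilution with little excess anhydride favours the intramolecular path. The benzyl and methyl ethers should survive the short exposure to dilute trifluoroacetic acid at or below room temperature.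

Step 13
Reactants: 18 5,7-bis(benzyloxy)-2-[4,5-bis(benzyloxy)-2-methoxyphenyl]-3,6,8-trimethoxy-4H-chromen-4-one
Product: 19 5,7,4',5'-tetrahydroxy-3,6,8,2'-tetramethoxyflavone
Conditions: H2 (1 atm), 10% Pd/C, THF/MeOH, rt
Reagents that add atoms: none
Why: Catalytic hydrogenolysis cleaves the four benzylic C–O bonds, while the methyl ethers and the tetrasubstituted, conjugated C2–C3 double bond of the chromone are inert at atmospheric pressure and room temperature.

**Compound list**

1 | 2,6-dimethoxyphenol (syringol) | COc1cccc(OC)c1O | starting material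
2 | 2-(benzyloxy)-1,3-dimethoxybenzene | COc1cccc(OC)c1OCc1ccccc1 | intermediate
3 | 3-(benzyloxy)-1,5-dibromo-2,4-dimethoxybenzene | COc1c(Br)cc(Br)c(OC)c1OCc1ccccc1 | intermediate
4 | 2,2'-[5-(benzyloxy)-4,6-dimethoxy-1,3-phenylene]bis(4,4,5,5-tetramethyl-1,3,2-dioxaborolane), the bis(pinacol boronate) | COc1c(B2OC(C)(C)C(C)(C)O2)cc(B2OC(C)(C)C(C)(C)O2)c(OC)c1OCc1ccccc1 | intermediate
5 | 5-(benzyloxy)-4,6-dimethoxybenzene-1,3-diol | COc1c(O)cc(O)c(OC)c1OCc1ccccc1 | intermediate
6 | 3,5-bis(benzyloxy)-2,4-dimethoxyphenol | COc1c(O)cc(OCc2ccccc2)c(OC)c1OCc1ccccc1 | intermediate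
7 | 3,4-bis(benzyloxy)benzaldehyde | O=Cc1ccc(OCc2ccccc2)c(OCc2ccccc2)c1 | starting material
8 | 4,5-bis(benzyloxy)-2-bromobenzaldehyde | O=Cc1cc(OCc2ccccc2)c(OCc2ccccc2)cc1Br | intermediate
9 | 4,5-bis(benzyloxy)-2-methoxybenzaldehyde | COc1cc(OCc2ccccc2)c(OCc2ccccc2)cc1C=O | intermediate
10 | methyl methoxyacetate | COCC(=O)OC | starting material
11 | lithium enolate of methyl methoxyacetate (chelated form, α-methoxy oxygen and O–Li on the same side) | CO/C=C(\[O-])OC.[Li+] | intermediate
12 | methyl 3-[4,5-bis(benzyloxy)-2-methoxyphenyl]-3-hydroxy-2-methoxypropanoate (racemic syn/anti mixture) | COC(C(=O)OC)C(O)c1cc(OCc2ccccc2)c(OCc2ccccc2)cc1OC | intermediate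
13 | methyl 3-[4,5-bis(benzyloxy)-2-methoxyphenyl]-2-methoxy-3-oxopropanoate (racemic) | COC(C(=O)OC)C(=O)c1cc(OCc2ccccc2)c(OCc2ccccc2)cc1OC | intermediate
14 | methyl (E)-3-[4,5-bis(benzyloxy)-2-methoxyphenyl]-3-chloro-2-methoxyprop-2-enoate | COC(=O)/C(OC)=C(/c1cc(OCc2ccccc2)c(OCc2ccccc2)cc1OC)Cl | intermediate
15 | methyl (E)-3-[3,5-bis(benzyloxy)-2,4-dimethoxyphenoxy]-3-[4,5-bis(benzyloxy)-2-methoxyphenyl]-2-methoxyprop-2-enoate | COC(=O)/C(OC)=C(/c1cc(OCc2ccccc2)c(OCc2ccccc2)cc1OC)Oc1cc(OCc2ccccc2)c(OC)c(OCc2ccccc2)c1OC | intermediate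
16 | (E)-3-[3,5-bis(benzyloxy)-2,4-dimethoxyphenoxy]-3-[4,5-bis(benzyloxy)-2-methoxyphenyl]-2-methoxyprop-2-enoic acid | OC(=O)/C(OC)=C(/c1cc(OCc2ccccc2)c(OCc2ccccc2)cc1OC)Oc1cc(OCc2ccccc2)c(OC)c(OCc2ccccc2)c1OC | intermediate
17 | mixed anhydride of 16 and trifluoroacetic acid (E) | FC(F)(F)C(=O)OC(=O)/C(OC)=C(/c1cc(OCc2ccccc2)c(OCc2ccccc2)cc1OC)Oc1cc(OCc2ccccc2)c(OC)c(OCc2ccccc2)c1OC | intermediate
18 | 5,7-bis(benzyloxy)-2-[4,5-bis(benzyloxy)-2-methoxyphenyl]-3,6,8-trimethoxy-4H-chromen-4-one | COc1cc(OCc2ccccc2)c(OCc2ccccc2)cc1-c1oc2c(OC)c(OCc3ccccc3)c(OC)c(OCc3ccccc3)c2c(=O)c1OC | intermediate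
19 | 5,7,4',5'-tetrahydroxy-3,6,8,2'-tetramethoxyflavone | COc1cc(O)c(O)cc1-c1oc2c(OC)c(O)c(OC)c(O)c2c(=O)c1OC | target

Total step count: 13
Longest linear sequence: 9 steps (steps 5 to 13, from 7)

**Steps most likely to fail**

1. Step 12.
- What may go wrong: the activated acid may be diverted by trifluoroacetylation of C4a, by five-membered closure onto ring B, by demethylative lactonisation through the 2'-methoxy oxygen, or by acid-induced loss and migration of benzyl groups.
- Fallback: anionic closure of the same bond, setting out from 15 and coming back at 18.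
- The separated E isomer of 15 would be brominated with NBS in MeCN at −20 °C at the only free carbon of ring A. This should give methyl (E)-3-[3,5-bis(benzyloxy)-2-bromo-4,6-dimethoxyphenoxy]-3-[4,5-bis(benzyloxy)-2-methoxyphenyl]-2-methoxyprop-2-enoate F1.
- Bromine–lithium exchange with n-BuLi in THF at −95 °C would give the corresponding aryllithium F2. This attacks the neighbouring methyl ester (Parham cyclisation) and expels methoxide to give 18.

2. Step 10.
- What may go wrong: addition to the tetrasubstituted β-carbon, which is loaded with donors, may be so slow that oxidation of the phenoxide or attack of the phenoxide on the ester takes over.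
- Fallback: the acceptor is raised to the aldehyde level, setting out from 14 and coming back at 16.
- iBu2AlH in CH2Cl2 at −78 °C would reduce 14 to (E)-3-[4,5-bis(benzyloxy)-2-methoxyphenyl]-3-chloro-2-methoxyprop-2-en-1-ol F3.
- MnO2 in CH2Cl2 would oxidise F3 to (E)-3-[4,5-bis(benzyloxy)-2-methoxyphenyl]-3-chloro-2-methoxyprop-2-enal F4, a β-chlorovinyl aldehyde that is a much stronger acceptor.
- Phenol 6 with Cs2CO3 in DMF at rt would then give (E)-3-[3,5-bis(benzyloxy)-2,4-dimethoxyphenoxy]-3-[4,5-bis(benzyloxy)-2-methoxyphenyl]-2-methoxyprop-2-enal F5.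
- Pinnick oxidation (NaClO2, NaH2PO4, t-BuOH/H2O) would give 16 directly. A large excess of 2-methylbut-2-ene is used to keep hypochlorous acid away from ring A.

3. Step 9.
- What may go wrong: activation of the poorly enolised ketone may stall, and forcing may bring chlorination at C2 or erosion of the benzyl ethers by HCl.
- Fallback: the leaving group is placed on the enolate oxygen and the C–O bond is made by catalysis, setting out from 13 and coming back at 15.
- Deprotonation of 13 with NaH and O-sulfonylation with (CF3SO2)2O in THF at −78 °C, through the chelated enolate, would give methyl (E)-3-[4,5-bis(benzyloxy)-2-methoxyphenyl]-2-methoxy-3-{[(trifluoromethyl)sulfonyl]oxy}prop-2-enoate F6.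
- F6 would be coupled with phenol 6 by zerovalent palladium catalysis (Pd2(dba)3, 2-(di-tert-butylphosphino)biphenyl, K3PO4, toluene, 100 °C; vinyl triflate–phenol C–O coupling) to give 15.

Further compounds
F1 | step 12 | methyl (E)-3-[3,5-bis(benzyloxy)-2-bromo-4,6-dimethoxyphenoxy]-3-[4,5-bis(benzyloxy)-2-methoxyphenyl]-2-methoxyprop-2-enoate | COC(=O)/C(OC)=C(/c1cc(OCc2ccccc2)c(OCc2ccccc2)cc1OC)Oc1c(Br)c(OCc2ccccc2)c(OC)c(OCc2ccccc2)c1OC
F2 | step 12 | aryllithium from F1, methyl (E)-3-[3,5-bis(benzyloxy)-2-lithio-4,6-dimethoxyphenoxy]-3-[4,5-bis(benzyloxy)-2-methoxyphenyl]-2-methoxyprop-2-enoate | COC(=O)/C(OC)=C(/c1cc(OCc2ccccc2)c(OCc2ccccc2)cc1OC)Oc1c([Li])c(OCc2ccccc2)c(OC)c(OCc2ccccc2)c1OC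
F3 | step 10 | (E)-3-[4,5-bis(benzyloxy)-2-methoxyphenyl]-3-chloro-2-methoxyprop-2-en-1-ol | OC/C(OC)=C(/c1cc(OCc2ccccc2)c(OCc2ccccc2)cc1OC)Cl
F4 | step 10 | (E)-3-[4,5-bis(benzyloxy)-2-methoxyphenyl]-3-chloro-2-methoxyprop-2-enal | O=C/C(OC)=C(/c1cc(OCc2ccccc2)c(OCc2ccccc2)cc1OC)Cl
F5 | step 10 | (E)-3-[3,5-bis(benzyloxy)-2,4-dimethoxyphenoxy]-3-[4,5-bis(benzyloxy)-2-methoxyphenyl]-2-methoxyprop-2-enal | O=C/C(OC)=C(/c1cc(OCc2ccccc2)c(OCc2ccccc2)cc1OC)Oc1cc(OCc2ccccc2)c(OC)c(OCc2ccccc2)c1OC
F6 | step 9 | methyl (E)-3-[4,5-bis(benzyloxy)-2-methoxyphenyl]-2-methoxy-3-{[(trifluoromethyl)sulfonyl]oxy}prop-2-enoate | COC(=O)/C(OC)=C(/c1cc(OCc2ccccc2)c(OCc2ccccc2)cc1OC)OS(=O)(=O)C(F)(F)F
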